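**Retrosynthetic overview**
1. Last cut: the 2-hydroxybenzyl group on C8, put on by Friedel–Crafts alkylation with salicyl alcohol at the only free carbon of ring A, after global debenzylation.
2. Ring C, the only ring that is made, is cut into three pieces joined in one flask: benzaldehyde (C2, O1), the enol silane of methyl acetate (C3, C4) and a 3,5-bis(benzyloxy)-4-alkylbenzyne (C4a≡C8a). The aldol makes C3–C2, the aldolate oxygen adds to C8a, and the C4a anion closes on the ester (C4–C4a).
3. Enabling feature: in ring A, O1 sits on C8a meta to the C5 and C7 oxygens, and the acyl carbon C4 sits on C4a next to C5–O. This is the pattern a 3-alkoxybenzyne imposes (nucleophile to the distal carbon, anion beside the alkoxy group). Ring C itself is a β-aryloxy ketone, a masked aldol of benzaldehyde.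
4. Aryne precursor: a symmetric phenol, ortho-brominated, then retro-Brook silyl shift and triflation. The phenol comes from 2,4,6-trihydroxybenzaldehyde, whose formyl carbon becomes the C6 methylene.
5. Chain: iterative benzyl–aryl cross-coupling (Suzuki–Miyaura twice, Negishi once), each CH2 arising from a formyl group. Ring order: the chain rings and ring A are bought aromatic; ring C is formed last.

Key step: step 17

Remark: C2 is (S) as drawn; in step 17 the antipode of the binaphthyl ligand that directs the nucleophile to the Si face of benzaldehyde is assumed, to be checked on methyl 3-hydroxy-3-phenylpropanoate.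
Remark on names: "chain benzyl" = 2-(benzyloxy)-5-{2-(benzyloxy)-5-{2-(benzyloxy)-5-[2-(benzyloxy)benzyl]benzyl}benzyl}benzyl. It has four rings; every CH2 sits ortho to the OBn of the outer ring and para to the OBn of the inner ring.

Step 1
Reactants: 1 2-(benzyloxy)benzyl bromide; 2 [4-(benzyloxy)-3-formylphenyl]boronic acid
Product: 3 2-(benzyloxy)-5-[2-(benzyloxy)benzyl]benzaldehyde
Conditions: Pd(PPh3)4 (3 mol%), K2CO3, DME/H2O, 80 °C
Reagents that add atoms: none
Why: Suzuki–Miyaura coupling of a benzylic bromide with an arylboronic acid is a standard diarylmethane synthesis, the boron para to the benzyloxy group fixes where the CH2 lands, and the untouched aldehyde is the handle for the next methylene.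

Step 2
Reactants: 3 2-(benzyloxy)-5-[2-(benzyloxy)benzyl]benzaldehyde
Product: 4 {2-(benzyloxy)-5-[2-(benzyloxy)benzyl]phenyl}methanol
Conditions: NaBH4, THF/MeOH, 0 °C
Reagents that add atoms: none
Why: Borohydride reduction of an aryl aldehyde is chemoselective and leaves benzyl ethers and the diarylmethane untouched.

Step 3
Reactants: 4 {2-(benzyloxy)-5-[2-(benzyloxy)benzyl]phenyl}methanol
Product: 5 1-(benzyloxy)-4-[2-(benzyloxy)benzyl]-2-(bromomethyl)benzene
Conditions: PBr3 (0.4 equiv), Et2O, 0 °C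
Reagents that add atoms: phosphorus tribromide BrP(Br)Br
Why: Conversion of an electron-rich benzylic alcohol into the bromide through its phosphite ester is routine and tolerated by aryl benzyl ethers at 0 °C.

Step 4
Reactants: 5 1-(benzyloxy)-4-[2-(benzyloxy)benzyl]-2-(bromomethyl)benzene; 2 [4-(benzyloxy)-3-formylphenyl]boronic acid
Product: 6 2-(benzyloxy)-5-{2-(benzyloxy)-5-[2-(benzyloxy)benzyl]benzyl}benzaldehyde
Conditions: Pd(PPh3)4 (3 mol%), K2CO3, DME/H2O, 80 °C
Reagents that add atoms: none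
Why: The same Suzuki–Miyaura benzyl–aryl coupling as in step 1 adds the third ring with its CH2 para to the new benzyloxy group.

Step 5
Reactants: 6 2-(benzyloxy)-5-{2-(benzyloxy)-5-[2-(benzyloxy)benzyl]benzyl}benzaldehyde
Product: 7 {2-(benzyloxy)-5-{2-(benzyloxy)-5-[2-(benzyloxy)benzyl]benzyl}phenyl}methanol
Conditions: NaBH4, THF/MeOH, 0 °C
Reagents that add atoms: none
Why: Chemoselective borohydride reduction of the aldehyde, as in step 2.

Step 6
Reactants: 7 {2-(benzyloxy)-5-{2-(benzyloxy)-5-[2-(benzyloxy)benzyl]benzyl}phenyl}methanol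
Product: 8 1-(benzyloxy)-4-{2-(benzyloxy)-5-[2-(benzyloxy)benzyl]benzyl}-2-(chloromethyl)benzene
Conditions: SOCl2, DMF (cat.), CH2Cl2, 0 °C
Reagents that add atoms: thionyl chloride ClS(Cl)=O
Why: Chlorination of a benzylic alcohol with thionyl chloride is standard, and the chloride is chosen because benzylic chlorides insert zinc with little Wurtz coupling.

Step 7
Reactants: 9 2-bromo-4-iodophenol
Product: 10 1-(benzyloxy)-2-bromo-4-iodobenzene
Conditions: BnBr, K2CO3, acetone, reflux
Reagents that add atoms: benzyl bromide BrCc1ccccc1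
Why: Williamson etherification of a phenol proceeds without touching the aryl halides.

Step 8
Reactants: 8 1-(benzyloxy)-4-{2-(benzyloxy)-5-[2-(benzyloxy)benzyl]benzyl}-2-(chloromethyl)benzene; 10 1-(benzyloxy)-2-bromo-4-iodobenzene
Product: 12 1-(benzyloxy)-2-bromo-4-{2-(benzyloxy)-5-{2-(benzyloxy)-5-[2-(benzyloxy)benzyl]benzyl}benzyl}benzene, via benzylzinc chloride 11 (not isolated)
Conditions: Zn dust, LiCl, THF, 25 °C; then 10, Pd(PPh3)4 (3 mol%), THF, 25 °C
Reagents that add atoms: none
Why: LiCl-assisted zinc insertion gives the benzylic zinc chloride, and in the Negishi coupling zerovalent palladium inserts into the C–I bond far faster than into the hindered, alkoxy-flanked C–Br bond, which is kept for step 11.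

Step 9
Reactants: 13 2,4,6-trihydroxybenzaldehyde
Product: 14 4-(allyloxy)-2,6-dihydroxybenzaldehyde
Conditions: allyl bromide (1.0 equiv), KHCO3, DMF, 25 °C
Reagents that add atoms: allyl bromide C=CCBr
Why: The 4-OH, para to the formyl group and not hydrogen-bonded, is the most acidic and is etherified first under bicarbonate (Williamson), which marks the oxygen that later becomes the triflate.

Step 10
Reactants: 14 4-(allyloxy)-2,6-dihydroxybenzaldehyde
Product: 15 4-(allyloxy)-2,6-bis(benzyloxy)benzaldehyde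
Conditions: BnBr (2.5 equiv), K2CO3, DMF, 60 °C
Reagents that add atoms: benzyl bromide BrCc1ccccc1
Why: Williamson benzylation of the two hydrogen-bonded ortho phenols needs carbonate and mild heating, which the allyl ether and aldehyde tolerate.

Step 11
Reactants: 12 tetramer aryl bromide; 15 4-(allyloxy)-2,6-bis(benzyloxy)benzaldehyde
Product: 17 racemic [4-(allyloxy)-2,6-bis(benzyloxy)phenyl](aryl)methanol (aryl = chain benzyl minus its CH2), via aryllithium 16 (not isolated)
Conditions: n-BuLi (1.05 equiv), THF, −78 °C; then 15, −78 → −20 °C; H2O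
Reagents that add atoms: none
Why: Bromine–lithium exchange is faster at −78 °C than any deprotonation of benzyl ethers or diarylmethanes, and 1,2-addition to the aldehyde gives a carbinol whose stereocentre is racemic and is removed in step 12.

Step 12
Reactants: 17 racemic diaryl carbinol
Product: 18 5-(allyloxy)-1,3-bis(benzyloxy)-2-(chain benzyl)benzene
Conditions: Et3SiH, CF3CO2H, CH2Cl2, −20 → 0 °C
Reagents that add atoms: none
Why: Ionic hydrogenation works because the diarylmethyl cation, stabilised by three ortho/para alkoxy groups, forms with little acid and is trapped by silane hydride, while allyl and benzyl ethers survive.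

Step 13
Reactants: 18 5-(allyloxy)-1,3-bis(benzyloxy)-2-(chain benzyl)benzene
Product: 19 3,5-bis(benzyloxy)-4-(chain benzyl)phenol
Conditions: Pd(PPh3)4 (5 mol%), morpholine, THF, 25 °C
Reagents that add atoms: none
Why: Tsuji–Trost deallylation of an aryl allyl ether with an amine scavenger is neutral and leaves benzyl ethers alone, and no aryl halide is present at this stage.

Step 14
Reactants: 19 3,5-bis(benzyloxy)-4-(chain benzyl)phenol
Product: 20 3,5-bis(benzyloxy)-2-bromo-4-(chain benzyl)phenol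
Conditions: NBS (1.0 equiv), CH2Cl2, −78 °C
Reagents that add atoms: N-bromosuccinimide O=C1CCC(=O)N1Br
Why: Electrophilic bromination goes ortho to the OH of the trioxygenated ring, far more nucleophilic than the mono-alkoxy chain rings, and since the two ortho positions are equivalent by symmetry and the para position is blocked only one monobromide can form.

Step 15
Reactants: 20 3,5-bis(benzyloxy)-2-bromo-4-(chain benzyl)phenol
Product: 23 3,5-bis(benzyloxy)-4-(chain benzyl)-2-(trimethylsilyl)phenyl trifluoromethanesulfonate, via silyl ether 21 (not isolated), via lithium phenoxide 22 (not isolated)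
Conditions: (Me3Si)2NH, THF, 65 °C, evaporate; n-BuLi, THF, −100 °C; then Tf2O, −100 → −78 °C
Reagents that add atoms: hexamethyldisilazane C[Si](C)(C)N[Si](C)(C)C; trifluoromethanesulfonic anhydride O=S(=O)(OS(=O)(=O)C(F)(F)F)C(F)(F)F
Why: O-silylation, bromine–lithium exchange, anionic 1,3 O→C silyl shift (retro-Brook rearrangement) and triflation of the resulting phenoxide is the standard access to 2-(trimethylsilyl)aryl triflates and puts silicon on C4a and the triflate on C8a.

Step 16
Reactants: 24 methyl acetate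
Product: 25 1-methoxy-1-(trimethylsilyloxy)ethene
Conditions: LDA, THF, −78 °C; then Me3SiCl
Reagents that add atoms: chlorotrimethylsilane C[Si](C)(C)Cl
Why: O-silylation of the lithium ester enolate gives the silyl ketene acetal needed for the Mukaiyama aldol.

Step 17
Reactants: 26 benzaldehyde; 25 1-methoxy-1-(trimethylsilyloxy)ethene; 23 silyl triflate
Product: 29 (2S)-5,7-bis(benzyloxy)-6-(chain benzyl)-2-phenylchroman-4-one, via silyl aldolate 27 (not isolated), via aryne 28 (not isolated)
Conditions: 26 (3.1 equiv), 25 (3.0 equiv), Ti(OiPr)4 (2 mol%), axially chiral 2-amino-2'-hydroxy-1,1'-binaphthyl/3-bromo-5-tert-butylsalicylaldehyde Schiff-base ligand (2.2 mol%), 3,5-di-tert-butylsalicylic acid (2 mol%), Et2O, −10 °C; then 23 (1.0 equiv), CsF (7 equiv), THF, 0 → 40 °C; H2O work-up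
Reagents that add atoms: none
Why: Proposed new method: the tetravalent-titanium Schiff-base/salicylate catalyst adds silyl ketene acetal 25 to the Si face of benzaldehyde (Mukaiyama aldol with silyl transfer), which makes the C3–C2 bond and sets C2 as (S) in silyl ether 27; fluoride then frees the alkoxide of 27 and, more slowly, eliminates Me3Si and triflate from 23 to give aryne 28 (C4a≡C8a). The alkoxide adds to C8a because the benzyloxy group on C5, next to C4a, polarises the triple bond so that the distal carbon C8a is the electrophilic one and the developing anion sits on C4a beside the C5–O bond, and C8a is also the less hindered end since its neighbour C8 carries only hydrogen. The C4a aryl anion then closes ring C by 6-exo-trig attack on the methyl ester carbonyl with loss of methoxide (C4–C4a), so O1–C8a and C4–C4a are made without touching any bond to C2, whose configuration is retained. The closest known reactions are the fluoride-induced annulation of 2-(trimethylsilyl)aryl triflates with salicylate esters to xanthones (O-arylation followed by acyl capture of the aryl anion) and the regioselective addition of nucleophiles to 3-alkoxybenzynes; new here are the aliphatic β-oxido ester partner and its generation in the same flask by an asymmetric aldol. The step needs the alkoxide to outrun proton quench of the aryl anion and base-induced opening of the product, which is addressed by using 27 in threefold excess so that the alkoxide is present before the aryne forms, by the aprotic solvent, and by Me3SiF formed in the flask, which re-silylates methoxide.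

Step 18
Reactants: 29 (2S)-5,7-bis(benzyloxy)-6-(chain benzyl)-2-phenylchroman-4-one
Product: 30 (2S)-5,7-dihydroxy-6-{2-hydroxy-5-{2-hydroxy-5-[2-hydroxy-5-(2-hydroxybenzyl)benzyl]benzyl}benzyl}-2-phenylchroman-4-one
Conditions: H2 (1 atm), 10% Pd/C, EtOAc/MeOH, 25 °C
Reagents that add atoms: none
Why: Hydrogenolysis of the six aryl benzyl ethers should be much faster than reduction of the hydrogen-bonded C4 ketone or cleavage of the cyclic C2–O1 ether, the diarylmethane links are inert, and the neutral medium leaves C2 untouched.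

Step 19
Reactants: 30 hexaphenol flavanone; 31 2-hydroxybenzyl alcohol
Product: 32 sarmentosumin C
Conditions: ZnCl2 (1.5 equiv), 1,4-dioxane, 40 °C, slow addition of 31 (1.1 equiv)
Reagents that add atoms: none
Why: Lewis-acid ionisation of salicyl alcohol to an ortho-quinone methide and Friedel–Crafts alkylation should occur at C8, the only unsubstituted carbon of the phloroglucinol ring A (between O1 and the 7-OH, para to the 5-OH) and far more nucleophilic than the ortho positions of the chain phenols, under non-basic conditions that leave C2 untouched.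

**Compound list**
1 | 2-(benzyloxy)benzyl bromide | BrCc1ccccc1OCc1ccccc1 | starting material
2 | [4-(benzyloxy)-3-formylphenyl]boronic acid | O=Cc1cc(B(O)O)ccc1OCc1ccccc1 | starting material
3 | 2-(benzyloxy)-5-[2-(benzyloxy)benzyl]benzaldehyde | O=Cc1cc(Cc2ccccc2OCc2ccccc2)ccc1OCc1ccccc1 | intermediate
4 | {2-(benzyloxy)-5-[2-(benzyloxy)benzyl]phenyl}methanol | OCc1cc(Cc2ccccc2OCc2ccccc2)ccc1OCc1ccccc1 | intermediate
5 | 1-(benzyloxy)-4-[2-(benzyloxy)benzyl]-2-(bromomethyl)benzene | BrCc1cc(Cc2ccccc2OCc2ccccc2)ccc1OCc1ccccc1 | intermediate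
6 | 2-(benzyloxy)-5-{2-(benzyloxy)-5-[2-(benzyloxy)benzyl]benzyl}benzaldehyde | O=Cc1cc(Cc2cc(Cc3ccccc3OCc3ccccc3)ccc2OCc2ccccc2)ccc1OCc1ccccc1 | intermediate
7 | {2-(benzyloxy)-5-{2-(benzyloxy)-5-[2-(benzyloxy)benzyl]benzyl}phenyl}methanol | OCc1cc(Cc2cc(Cc3ccccc3OCc3ccccc3)ccc2OCc2ccccc2)ccc1OCc1ccccc1 | intermediate
8 | 1-(benzyloxy)-4-{2-(benzyloxy)-5-[2-(benzyloxy)benzyl]benzyl}-2-(chloromethyl)benzene | ClCc1cc(Cc2cc(Cc3ccccc3OCc3ccccc3)ccc2OCc2ccccc2)ccc1OCc1ccccc1 | intermediate
9 | 2-bromo-4-iodophenol | Oc1ccc(I)cc1Br | starting material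
10 | 1-(benzyloxy)-2-bromo-4-iodobenzene | Brc1cc(I)ccc1OCc1ccccc1 | intermediate
11 | benzylzinc chloride derived from 8 | Cl[Zn]Cc1cc(Cc2cc(Cc3ccccc3OCc3ccccc3)ccc2OCc2ccccc2)ccc1OCc1ccccc1 | intermediate
12 | 1-(benzyloxy)-2-bromo-4-{2-(benzyloxy)-5-{2-(benzyloxy)-5-[2-(benzyloxy)benzyl]benzyl}benzyl}benzene (tetramer aryl bromide) | Brc1cc(Cc2cc(Cc3cc(Cc4ccccc4OCc4ccccc4)ccc3OCc3ccccc3)ccc2OCc2ccccc2)ccc1OCc1ccccc1 | intermediate
13 | 2,4,6-trihydroxybenzaldehyde | O=Cc1c(O)cc(O)cc1O | starting material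
14 | 4-(allyloxy)-2,6-dihydroxybenzaldehyde | O=Cc1c(O)cc(OCC=C)cc1O | intermediate
15 | 4-(allyloxy)-2,6-bis(benzyloxy)benzaldehyde | O=Cc1c(OCc2ccccc2)cc(OCC=C)cc1OCc1ccccc1 | intermediate
16 | aryllithium derived from 12 (Li in place of Br) | [Li]c1cc(Cc2cc(Cc3cc(Cc4ccccc4OCc4ccccc4)ccc3OCc3ccccc3)ccc2OCc2ccccc2)ccc1OCc1ccccc1 | intermediate
17 | racemic [4-(allyloxy)-2,6-bis(benzyloxy)phenyl](tetramer aryl)methanol | OC(c1cc(Cc2cc(Cc3cc(Cc4ccccc4OCc4ccccc4)ccc3OCc3ccccc3)ccc2OCc2ccccc2)ccc1OCc1ccccc1)c1c(OCc2ccccc2)cc(OCC=C)cc1OCc1ccccc1 | intermediate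
18 | 5-(allyloxy)-1,3-bis(benzyloxy)-2-(chain benzyl)benzene | C=CCOc1cc(OCc2ccccc2)c(Cc2cc(Cc3cc(Cc4cc(Cc5ccccc5OCc5ccccc5)ccc4OCc4ccccc4)ccc3OCc3ccccc3)ccc2OCc2ccccc2)c(OCc2ccccc2)c1 | intermediate
19 | 3,5-bis(benzyloxy)-4-(chain benzyl)phenol | Oc1cc(OCc2ccccc2)c(Cc2cc(Cc3cc(Cc4cc(Cc5ccccc5OCc5ccccc5)ccc4OCc4ccccc4)ccc3OCc3ccccc3)ccc2OCc2ccccc2)c(OCc2ccccc2)c1 | intermediate
20 | 3,5-bis(benzyloxy)-2-bromo-4-(chain benzyl)phenol | Oc1cc(OCc2ccccc2)c(Cc2cc(Cc3cc(Cc4cc(Cc5ccccc5OCc5ccccc5)ccc4OCc4ccccc4)ccc3OCc3ccccc3)ccc2OCc2ccccc2)c(OCc2ccccc2)c1Br | intermediate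
21 | trimethylsilyl ether of 20 | C[Si](C)(C)Oc1cc(OCc2ccccc2)c(Cc2cc(Cc3cc(Cc4cc(Cc5ccccc5OCc5ccccc5)ccc4OCc4ccccc4)ccc3OCc3ccccc3)ccc2OCc2ccccc2)c(OCc2ccccc2)c1Br | intermediate
22 | lithium 3,5-bis(benzyloxy)-4-(chain benzyl)-2-(trimethylsilyl)phenoxide | [Li]Oc1cc(OCc2ccccc2)c(Cc2cc(Cc3cc(Cc4cc(Cc5ccccc5OCc5ccccc5)ccc4OCc4ccccc4)ccc3OCc3ccccc3)ccc2OCc2ccccc2)c(OCc2ccccc2)c1[Si](C)(C)C | intermediate
23 | 3,5-bis(benzyloxy)-4-(chain benzyl)-2-(trimethylsilyl)phenyl trifluoromethanesulfonate | O=S(=O)(Oc1cc(OCc2ccccc2)c(Cc2cc(Cc3cc(Cc4cc(Cc5ccccc5OCc5ccccc5)ccc4OCc4ccccc4)ccc3OCc3ccccc3)ccc2OCc2ccccc2)c(OCc2ccccc2)c1[Si](C)(C)C)C(F)(F)F | intermediate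
24 | methyl acetate | COC(C)=O | starting material
25 | 1-methoxy-1-(trimethylsilyloxy)ethene | C=C(OC)O[Si](C)(C)C | intermediate
26 | benzaldehyde | O=Cc1ccccc1 | starting material
27 | methyl (3S)-3-phenyl-3-(trimethylsilyloxy)propanoate | COC(=O)C[C@@H](c1ccccc1)O[Si](C)(C)C | intermediate
28 | 3,5-bis(benzyloxy)-4-(chain benzyl)benzyne (triple bond C4a≡C8a of the later flavanone) | C1#CC(OCc2ccccc2)=C(Cc2cc(Cc3cc(Cc4cc(Cc5ccccc5OCc5ccccc5)ccc4OCc4ccccc4)ccc3OCc3ccccc3)ccc2OCc2ccccc2)C(OCc2ccccc2)=C1 | intermediate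
29 | (2S)-5,7-bis(benzyloxy)-6-(chain benzyl)-2-phenylchroman-4-one | O=C1C[C@@H](c2ccccc2)Oc2cc(OCc3ccccc3)c(Cc3cc(Cc4cc(Cc5cc(Cc6ccccc6OCc6ccccc6)ccc5OCc5ccccc5)ccc4OCc4ccccc4)ccc3OCc3ccccc3)c(OCc3ccccc3)c21 | intermediate
30 | (2S)-5,7-dihydroxy-6-{2-hydroxy-5-{2-hydroxy-5-[2-hydroxy-5-(2-hydroxybenzyl)benzyl]benzyl}benzyl}-2-phenylchroman-4-one | O=C1C[C@@H](c2ccccc2)Oc2cc(O)c(Cc3cc(Cc4cc(Cc5cc(Cc6ccccc6O)ccc5O)ccc4O)ccc3O)c(O)c21 | intermediate
31 | 2-hydroxybenzyl alcohol | OCc1ccccc1O | starting material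
32 | sarmentosumin C | O=C1C[C@@H](c2ccccc2)Oc2c(Cc3ccccc3O)c(O)c(Cc3cc(Cc4cc(Cc5cc(Cc6ccccc6O)ccc5O)ccc4O)ccc3O)c(O)c21 | target

**Step count and risks**
Total steps: 19. Longest linear sequence: 15 steps (steps 1–6, 8, 11–15, 17–19).

Steps most likely to fail:

Step 17. The intermolecular capture of the aryne by the secondary alkoxide may be too slow, so that aryne self-reaction or attack of the alkoxide at the sulfonyl sulfur takes over. The C4a anion may be protonated before acyl capture. Retro-aldol of the alkoxide or base-induced opening of the flavanone may erode the configuration at C2. The fallback uses known chemistry and sets out from 20. Treatment with n-BuLi (2.2 equiv, THF, −78 °C; phenoxide formation and bromine–lithium exchange) and then N-methoxy-N-methylacetamide should give 1-[4,6-bis(benzyloxy)-2-hydroxy-5-(chain benzyl)phenyl]ethanone F1. Condensation with Me2NCH(OMe)2 in toluene at 90 °C should give (E)-3-(dimethylamino)-1-[4,6-bis(benzyloxy)-2-hydroxy-5-(chain benzyl)phenyl]prop-2-en-1-one F2. HCl in CH2Cl2 should close it to 5,7-bis(benzyloxy)-6-(chain benzyl)-4H-chromen-4-one F3. Asymmetric conjugate addition of PhB(OH)2 [Pd(OCOCF3)2, 4-tert-butyl-2-(pyridin-2-yl)-4,5-dihydrooxazole in the antipode that gives 2S, NH4PF6, H2O, ClCH2CH2Cl, 60 °C] should then give 29, where the route is rejoined before step 18.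

Step 19. Alkylation may not stop at C8: the chain phenols may be C- or O-alkylated, hydroxybenzyl groups may migrate under the Lewis acid, and the 5-hydroxyflavanone may partly racemise by ring opening. The fallback sets out from 29 and comes back at 32. NBS in MeCN at 0 °C should brominate C8, the only free position of the trioxygenated ring, to give (2S)-5,7-bis(benzyloxy)-8-bromo-6-(chain benzyl)-2-phenylchroman-4-one F4. 2-(Benzyloxy)benzylzinc bromide F5, made from 1 with zinc dust and LiCl in THF, is coupled with F4 under Pd(OAc)2/SPhos catalysis (Negishi, THF, 25 °C) to give (2S)-5,7-bis(benzyloxy)-8-[2-(benzyloxy)benzyl]-6-(chain benzyl)-2-phenylchroman-4-one F6. Hydrogenolysis under the conditions of step 18 should then give 32.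

Step 18. Hydrogenolysis may go too far (opening of the benzylic C2–O1 bond, reduction of the ketone) or stall on partly debenzylated, poorly soluble material. The fallback runs from 29 to 30 with BCl3 and pentamethylbenzene in CH2Cl2 at −78 °C, a non-reductive Lewis-acid debenzylation with a cation scavenger. It makes no new compound (entry F0).

Further compounds
F1 | step 17 | 1-[4,6-bis(benzyloxy)-2-hydroxy-5-(chain benzyl)phenyl]ethanone | CC(=O)c1c(O)cc(OCc2ccccc2)c(Cc2cc(Cc3cc(Cc4cc(Cc5ccccc5OCc5ccccc5)ccc4OCc4ccccc4)ccc3OCc3ccccc3)ccc2OCc2ccccc2)c1OCc1ccccc1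
F2 | step 17 | (E)-3-(dimethylamino)-1-[4,6-bis(benzyloxy)-2-hydroxy-5-(chain benzyl)phenyl]prop-2-en-1-one | CN(C)/C=C/C(=O)c1c(O)cc(OCc2ccccc2)c(Cc2cc(Cc3cc(Cc4cc(Cc5ccccc5OCc5ccccc5)ccc4OCc4ccccc4)ccc3OCc3ccccc3)ccc2OCc2ccccc2)c1OCc1ccccc1
F3 | step 17 | 5,7-bis(benzyloxy)-6-(chain benzyl)-4H-chromen-4-one | O=c1ccoc2cc(OCc3ccccc3)c(Cc3cc(Cc4cc(Cc5cc(Cc6ccccc6OCc6ccccc6)ccc5OCc5ccccc5)ccc4OCc4ccccc4)ccc3OCc3ccccc3)c(OCc3ccccc3)c12
F4 | step 19 | (2S)-5,7-bis(benzyloxy)-8-bromo-6-(chain benzyl)-2-phenylchroman-4-one | O=C1C[C@@H](c2ccccc2)Oc2c(Br)c(OCc3ccccc3)c(Cc3cc(Cc4cc(Cc5cc(Cc6ccccc6OCc6ccccc6)ccc5OCc5ccccc5)ccc4OCc4ccccc4)ccc3OCc3ccccc3)c(OCc3ccccc3)c21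
F5 | step 19 | 2-(benzyloxy)benzylzinc bromide | Br[Zn]Cc1ccccc1OCc1ccccc1
F6 | step 19 | (2S)-5,7-bis(benzyloxy)-8-[2-(benzyloxy)benzyl]-6-(chain benzyl)-2-phenylchroman-4-one | O=C1C[C@@H](c2ccccc2)Oc2c(Cc3ccccc3OCc3ccccc3)c(OCc3ccccc3)c(Cc3cc(Cc4cc(Cc5cc(Cc6ccccc6OCc6ccccc6)ccc5OCc5ccccc5)ccc4OCc4ccccc4)ccc3OCc3ccccc3)c(OCc3ccccc3)c21
F0 | step 18 | none | none
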